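The larch run, which is the flask itself followed so far, climbs steeply in target and then lies flat.

- larch: solid substrate 0.25 M; partner 0.50 M; temperature 25 °C; the very flask that is asked about, followed so far
- flask: solid substrate 0.25 M; partner 0.500 M; temperature 25 °C; time 20 min

larch run (percent of the solid substrate charged): time / min: target / % = 1.50: 11.4; 2.50: 15.8; 4.00: 16.6; 8.00: 17.2; 12.0: 17.4; 20.0: 17.3

(each reading ± 0.3 percentage points)

- Sunday's: at 20 min add partner, 50.0% of the amount charged, then wait 20 min
- Tuesday's: at 20 min raise the temperature by 15 K, then wait 20 min
- Saturday's: change nothing and wait 20 min more
- Friday's: at 20 min take out 90% of the target then present, then wait 20 min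

1. target, in percent of the solid substrate first charged, at 20 min
2. the remedy with the largest gain of target, or "none" below 2 percentage points (Sunday's / Tuesday's / Saturday's / Friday's / none)
3. target present, with what was taken out counted in, in percent of the solid substrate first charged, after Saturday's
4. target present, with what was taken out counted in, in percent of the solid substrate first charged, after Friday's

- given per volume of solution although it is solid: solid substrate
- what is taken out of target is counted as made
- the earlier runs were read with a standard deviation of 0.3 percentage points
- at the start none of the solid substrate is in solution
- the earlier runs do not show what temperature does; that part of a forecast is a guess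
- additions bring no volume worth counting

The bench rule says that the smaller charge, the limiting reagent, sets the ceiling: partner stands at 2.00 times the solid substrate, so the rule promises 100% of the solid substrate as target. The rule stops working at the larch plateau. The last three readings average 17.3%, and counted one to one this is 8.65% of the partner charge, so [target] in the larch run flattens at 0.0433 M under both ceilings.

The plateau can therefore be frozen and the distance below it watched. That distance is 5.9 percentage points at 1.50 min and 1.5 points at 2.50 min, so it halves in 0.506 min. This gap half-time, the time in which target's distance below its plateau halves, is a reading and carries the scatter of 0.3 points.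

The flask's 20 min holds 39.5 gap half-times, so the reckoning here commits to 17.3% for now and after Saturday's. The readings show a flat line, and both a balance, which re-forms target after Friday's, and a stopped supply, which does not, give a flat line, so this reckoning leaves Friday's open.

The forecast does not leave it open: “I read this as an equilibrium”. It gives 17.3% for now, 17.3% after Saturday's and 31% after Friday's (range 26% to 33%), and it names Friday's.

The flask gives 17.2% for now, 17.2% after Saturday's and 17.2% after Friday's, which is 14 points under the forecast. The remedy with the largest gain is Sunday's, at 23 points.

    starting material ⇌ tautomer (K = 1.50, k = 0.130 s⁻¹, Ea = 66.0 kJ mol⁻¹, ΔH = −2.00 kJ mol⁻¹)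
    starting material + partner → isomer of the product (k = 0.0500 M⁻¹ s⁻¹, Ea = 56.0 kJ mol⁻¹)
    partner + tautomer → target (k = 0.0790 M⁻¹ s⁻¹, Ea = 58.0 kJ mol⁻¹)
    solid substrate ⇌ starting material, rate k4*(cs4 - [starting material]) while solid is left; crystals form when [starting material] > cs4 (solubility = 0.170 M, k = 0.0140 s⁻¹)
    2 partner → self-condensation product (k = 0.0240 M⁻¹ s⁻¹, Ea = 67.0 kJ mol⁻¹)
    partner → decomposed reagent (k = 0.0130 s⁻¹, Ea = 74.0 kJ mol⁻¹)
    (constants at 25 °C)

The flask has come to rest: at 20.0 min it holds 0% of its partner and 0% of its solid substrate as solid. Taken as a steady half-time of partner, the gap half-time gives an estimate of 2.86 min for partner to fall under a fiftieth of its charge, and the flask shows 2.55 min. In the neighbour kept at 10 °C, the 0.109% of partner left at 20.0 min counts, taken the same way, to a steady half-time of 2.03 min, against the 0.506 min read from the larch run. Ten times the time, 200 min, is 395 gap half-times in the flask, and target then stands at 17.2%, the length of the run making no difference.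

The numbers in the tables are simulated with constants of no real substance, and the scatter is random.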